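The data come from a simulation for substances that don't exist, and the scatter is random.

- In this closed flask X (free monomer), Q (monomer in chains) and a missing part always add up to the X charged; in the alder run at 5.00 d the missing part is 45.4 %.
- G is the initiator and D a further species. dp is the monomer in chains over the chains begun, and c is the part of X reacted.

in all of them: X 0.034 M; G 1.4 mM

| flask | D | remark | time |
|---|---|---|---|
| alder | 0.87 mM | run made earlier |  |
| oak | 2 mM | run made earlier |  |
| flask | 1.3 mM |  | 4.0 d |

- alder (time / d: Q / %, X / %): 0.250: 7.3, 88.3; 0.833: 21.1, 66.9; 1.25: 26.3, 60.1; 2.08: 29.5, 45.0; 3.00: 30.7, 38.4; 4.00: 26.8, 35.7; 5.00: 23.0, 31.6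
- oak (time / d: Q / %, X / %): 0.625: 9.5, 80.7; 1.25: 16.7, 65.4; 2.08: 20.1, 51.2; 3.00: 23.8, 44.3; 4.00: 23.9, 36.1; 5.00: 20.8, 32.9

(standard deviation of a reading: 1 percentage point)

- the average divides the monomer in chains by the number of chains begun, living and dead together
- the earlier runs do not show the number of chains; that part of a forecast is a guess

- average number of monomer units in a chain (chains begun, living or dead) at 4.0 d
- part of the X that has reacted at 4.0 d

- I start from growth alone, X into Q: then Q is simply what X has lost.
- I add a return step, Q back to X. Q now stops rising at one level of X, the equilibrium monomer level. Around the top of Q I read X at 41.7 % in alder and 40.2 % in oak, though D differs, so I take X_c, the level of X at which Q stops rising, as 41.0 %. These two steps put Q at 59.0 %.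
- I add the missing part: X slips under X_c and Q turns down, from 30.7 % to 23.0 % in alder.
- Interpolating in D for this flask at 4.0 d, I reckon X 35.9 %, below X_c, so c is 64.1 %, with Q 25.7 %.
- The chains are not shown. One chain per G gives dp 6.24. D is about as plentiful as G, so I guess 0.5 of G begins chains, and dp is 12.5.
- The forecast is dp 8 and c 64 %, with the remark “Initiation may be incomplete, which would raise dp”.
- The flask gives dp 16.1 and c 64.4 %.

    X + G → E + Q (k = 1.70 M⁻¹ min⁻¹)
    X + E → Q + E, rate k2*[E]*[X] (k = 0.530 M⁻¹ min⁻¹)
    Q + E → X + E, rate k3*[E] as long as [Q] is above zero (k = 0.00740 min⁻¹)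
    G → Z (k = 0.0110 min⁻¹)
    X → L (k = 1.20 × 10⁻⁴ min⁻¹)
    G + D → J (k = 89.0 M⁻¹ min⁻¹)

- In the flask at 4.0 d, X is 0.869 of X_c, and Q is made at 0.867 of the rate at which it is taken away. E, the living ends that count the chains, stands at 5.49 × 10⁻⁴ M, which is 0.392 of the G charged against my 0.5. The same flask read at 6.0 d has X at 31 %, 0.756 of X_c, further under it, and Q there is lower, at 19.1 %. E in that flask stands at 5.49 × 10⁻⁴ M as before, and its dp is down with Q, at 11.8.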